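**Retrosynthetic overview**

1. The target 20 comes from flavanone 18 by O-methylation of the C5 hydroxyl and removal of the 4'-O-benzyl group.
2. The strategy rests on ring A: C5, C6 and C7 each carry oxygen and C8 carries hydrogen. These four carbons map onto C1–C4 of the 1,2,3-trioxygenated vinylketene acetal 7, and C4a=C8a is the enol-ether double bond of ring C. Ring A is disconnected at C8–C8a and C4a–C5.
3. The dienophile is the 5-phenylsulfinyl dihydropyranone 14. A sulfinyl group is chosen because H-8a of the cycloadduct is cis to the sulfur group and not acidic, so only a thermal syn elimination can restore C4a=C8a.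
4. Sulfoxide 14 comes from dihydropyranone 11 by C5 sulfenylation and S-oxidation. 11 comes from an asymmetric hetero-Diels-Alder reaction of O-benzylvanillin 8 with diene 9, which closes ring C and sets C2.
5. Diene 7 comes from methyl methoxyacetate 1 by acetylation, enol etherification and dienolate silylation. Ring order: ring B is purchased, ring C is formed in step 4, ring A in step 7.

Key step: step 7

Assumption: the titanium complex of (S)-BINOL is taken to deliver the diene to the Si face of the aryl aldehyde, as the same ligand does in carbonyl allylation; if the sense proves opposite, (R)-BINOL is used.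

**Step 1**
Reactants: 1 methyl methoxyacetate
Product: 3 methyl 2-methoxy-3-oxobutanoate (racemic), via lithium enolate of methyl methoxyacetate 2 (not isolated)
Conditions: 1 (2.0 equiv), LiN(iPr)2 (2.0 equiv), THF, −78 °C; AcCl (1.0 equiv), −78 °C; aq. NH4Cl
Reagents that add atoms: acetyl chloride, CC(=O)Cl
Why: Claisen-type C-acylation of a preformed ester lithium enolate by an acid chloride, the second equivalent of enolate deprotonating the more acidic β-keto ester as it forms, should give 3 on work-up.

**Step 2**
Reactants: 3 methyl 2-methoxy-3-oxobutanoate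
Product: 5 methyl (2Z)-2,3-dimethoxybut-2-enoate, via methyl 2,3,3-trimethoxybutanoate 4 (not isolated)
Conditions: HC(OMe)3, cat. p-TsOH, MeOH, 50 °C; then distil from cat. p-TsOH (−MeOH)
Reagents that add atoms: trimethyl orthoformate, COC(OC)OC
Why: Acid-catalysed ketalisation by the orthoformate followed by loss of methanol is the standard enol etherification of β-keto esters and should give the conjugated enol ether, expected mainly with the methyl group cis to the ester; a deconjugated isomer would lead to the same dienolate in step 3.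

**Step 3**
Reactants: 5 methyl (2Z)-2,3-dimethoxybut-2-enoate
Product: 7 (1E)-1,2,3-trimethoxy-1-(trimethylsilyloxy)buta-1,3-diene, via lithium dienolate 6 (not isolated)
Conditions: LiN(iPr)2 (1.1 equiv), THF, −78 °C; Me3SiCl, −78 °C → rt; pentane, filter under N2, distil; use at once
Reagents that add atoms: chlorotrimethylsilane, C[Si](C)(C)Cl
Why: Carbonyl-directed γ-deprotonation of the 3-alkoxycrotonate to the extended dienolate and O-silylation is the established route to 1-alkoxy-1-silyloxy dienes; the geometry of the ketene acetal has no bearing on the product of step 7.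

**Step 4**
Reactants: 8 4-(benzyloxy)-3-methoxybenzaldehyde; 9 (E)-1-methoxy-3-(trimethylsilyloxy)buta-1,3-diene
Product: 11 (2S)-2-[4-(benzyloxy)-3-methoxyphenyl]-2,3-dihydro-4H-pyran-4-one, via silylated aldol adduct 10 (not isolated)
Conditions: (S)-BINOL (20 mol %), Ti(OiPr)4 (10 mol %), 4 Å MS, Et2O, −20 °C; then CF3CO2H, CH2Cl2, 0 °C; recrystallise
Reagents that add atoms: none
Why: This is a catalytic asymmetric hetero-Diels-Alder reaction in its Mukaiyama aldol/cyclisation form: the chiral titanium BINOLate directs the diene to the Si face of the aldehyde, which sets C2 as S, and acid then closes ring C with loss of methanol; recrystallisation should raise the enantiomeric purity if needed.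

**Step 5**
Reactants: 11 (2S)-2-[4-(benzyloxy)-3-methoxyphenyl]-2,3-dihydro-4H-pyran-4-one
Product: 13 (2S)-2-[4-(benzyloxy)-3-methoxyphenyl]-5-(phenylsulfanyl)-2,3-dihydro-4H-pyran-4-one, via 6-chloro-5-(phenylsulfanyl)tetrahydropyran-4-one adduct 12 (not isolated)
Conditions: PhSSPh (0.55 equiv), SO2Cl2 (0.55 equiv), CH2Cl2, 0 °C; add to 11, CH2Cl2, −78 °C; then Et3N (1.5 equiv), −78 → 0 °C
Reagents that add atoms: diphenyl disulfide, c1ccc(SSc2ccccc2)cc1 (converted in the flask into benzenesulfenyl chloride, ClSc1ccccc1)
Why: Electrophilic sulfenylation of an enol ether: the sulfenyl chloride adds across C5=C6 with sulfur at the nucleophilic C5 and chloride at the acetal carbon, and the amine removes HCl through the acidic H-5, as in the sulfenylation of glycals and enaminones; C2 is not involved.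

**Step 6**
Reactants: 13 (2S)-2-[4-(benzyloxy)-3-methoxyphenyl]-5-(phenylsulfanyl)-2,3-dihydro-4H-pyran-4-one
Product: 14 (2S)-2-[4-(benzyloxy)-3-methoxyphenyl]-5-(phenylsulfinyl)-2,3-dihydro-4H-pyran-4-one (both sulfur epimers)
Conditions: mCPBA (1.0 equiv), CH2Cl2, −78 → −30 °C; aq. NaHCO3
Reagents that add atoms: 3-chloroperoxybenzoic acid, O=C(OO)c1cccc(Cl)c1
Why: One equivalent of peracid at low temperature oxidises the sulfide chemoselectively to the sulfoxide and leaves the electron-poor enone double bond alone; the sulfur configuration is irrelevant because sulfur is lost in step 7.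

**Step 7**
Reactants: 14 (2S)-2-[4-(benzyloxy)-3-methoxyphenyl]-5-(phenylsulfinyl)-2,3-dihydro-4H-pyran-4-one; 7 (1E)-1,2,3-trimethoxy-1-(trimethylsilyloxy)buta-1,3-diene
Product: 18 (2S)-2-[4-(benzyloxy)-3-methoxyphenyl]-5-hydroxy-6,7-dimethoxychroman-4-one, via cycloadduct 15 (not isolated), via 5,8-dihydro ketal 16 (not isolated), via aryl trimethylsilyl ether 17 (not isolated)
Conditions: 7 (2.5 equiv), PhMe, 0 °C → rt, then 70 °C; then 1 M HCl, THF, rt
Reagents that add atoms: none
Why: Proposed new method: The electron-rich vinylketene acetal 7 should add to the C4a=C8a bond of 14 in a polarity-matched, probably highly asynchronous [4+2] cycloaddition (the CH2 terminus of 7 to C8a, the ketene acetal carbon to C4a) to give 15 with the sulfinyl group and H-8a cis; warming should then cause thermal syn elimination of benzenesulfenic acid to restore C4a=C8a (16), and acid-promoted loss of methanol from the C5 mixed ketal with removal of one H-8 aromatises ring A to the silyl ether 17, which is hydrolysed to 18 on work-up. The closest known reaction type is the Diels-Alder aromatisation of 1-alkoxy-1-silyloxy dienes with halogen- or sulfinyl-activated quinones, enones and 3-substituted chromones; a 5-sulfinyl-2,3-dihydropyran-4-one and a 1,2,3-trioxygenated diene have not been combined in this way. Ring A is closed as a six-membered carbocycle by intermolecular [4+2] cycloaddition or, if the addition is stepwise, by Mukaiyama-Michael attack at C8a followed by 6-exo-trig closure of the C4a enolate onto the ester-derived C5. No lasting stereocentre is formed, since C4a, C5 and C8a all become sp2, and C2, set in step 4, lies outside the reacting system and meets no base. The step needs regioselectivity (C8 to C8a, C5 to C4a), which the match between the nucleophilic CH2 terminus of the diene and C8a (β to both the ketone and the sulfinyl group and bearing O1) should secure, and it needs the cis relation of sulfinyl and H-8a, which suprafacial addition to the dienophile guarantees. A sulfinyl and not a sulfonyl activator is used because H-8a is not acidic, so only a syn-periplanar thermal elimination can remove the sulfur group under conditions that leave ring C closed.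

**Step 8**
Reactants: 18 (2S)-2-[4-(benzyloxy)-3-methoxyphenyl]-5-hydroxy-6,7-dimethoxychroman-4-one
Product: 19 (2S)-2-[4-(benzyloxy)-3-methoxyphenyl]-5,6,7-trimethoxychroman-4-one
Conditions: MeI (10 equiv), Ag2O (3 equiv), DMF, rt, dark
Reagents that add atoms: iodomethane, CI
Why: Williamson-type O-methylation under essentially neutral silver oxide conditions should alkylate the hydrogen-bonded C5 hydroxyl without the base-induced E1cB opening of ring C that would racemise C2.

**Step 9**
Reactants: 19 (2S)-2-[4-(benzyloxy)-3-methoxyphenyl]-5,6,7-trimethoxychroman-4-one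
Product: 20 agecorynin E, (2S)-2-(4-hydroxy-3-methoxyphenyl)-5,6,7-trimethoxychroman-4-one
Conditions: H2 (1 atm), 10% Pd/C, EtOAc, rt; stop after one equivalent of H2
Reagents that add atoms: none
Why: Catalytic hydrogenolysis of the benzyl aryl ether in a non-acidic solvent, stopped at one equivalent of hydrogen, should free the 4'-phenol while the ketone and the cyclic benzylic C2–O1 bond, which react more slowly, are kept.

**Compound list**

1 | methyl methoxyacetate | COCC(=O)OC | starting material
2 | lithium enolate of methyl methoxyacetate (chelated) | CO/C=C(/OC)O[Li] | intermediate (not isolated)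
3 | methyl 2-methoxy-3-oxobutanoate (racemic) | CC(=O)C(OC)C(=O)OC | intermediate
4 | methyl 2,3,3-trimethoxybutanoate (racemic) | COC(=O)C(OC)C(C)(OC)OC | intermediate (not isolated)
5 | methyl (2Z)-2,3-dimethoxybut-2-enoate | C/C(OC)=C(/OC)C(=O)OC | intermediate
6 | lithium dienolate of 5 | C=C(OC)/C(OC)=C(/OC)O[Li] | intermediate (not isolated)
7 | (1E)-1,2,3-trimethoxy-1-(trimethylsilyloxy)buta-1,3-diene | C=C(OC)/C(OC)=C(/OC)O[Si](C)(C)C | intermediate
8 | 4-(benzyloxy)-3-methoxybenzaldehyde | COc1cc(C=O)ccc1OCc1ccccc1 | starting material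
9 | (E)-1-methoxy-3-(trimethylsilyloxy)buta-1,3-diene | CO/C=C/C(=C)O[Si](C)(C)C | starting material
10 | (1E,5S)-5-[4-(benzyloxy)-3-methoxyphenyl]-1-methoxy-5-(trimethylsilyloxy)pent-1-en-3-one | COc1cc([C@@H](O[Si](C)(C)C)CC(=O)/C=C/OC)ccc1OCc1ccccc1 | intermediate (not isolated)
11 | (2S)-2-[4-(benzyloxy)-3-methoxyphenyl]-2,3-dihydro-4H-pyran-4-one | COc1cc([C@@H]2CC(=O)C=CO2)ccc1OCc1ccccc1 | intermediate
12 | (2S)-2-[4-(benzyloxy)-3-methoxyphenyl]-6-chloro-5-(phenylsulfanyl)tetrahydro-4H-pyran-4-one (C5 and C6 isomers) | COc1cc([C@@H]2CC(=O)C(Sc3ccccc3)C(Cl)O2)ccc1OCc1ccccc1 | intermediate (not isolated)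
13 | (2S)-2-[4-(benzyloxy)-3-methoxyphenyl]-5-(phenylsulfanyl)-2,3-dihydro-4H-pyran-4-one | COc1cc([C@@H]2CC(=O)C(Sc3ccccc3)=CO2)ccc1OCc1ccccc1 | intermediate
14 | (2S)-2-[4-(benzyloxy)-3-methoxyphenyl]-5-(phenylsulfinyl)-2,3-dihydro-4H-pyran-4-one (both sulfur epimers) | COc1cc([C@@H]2CC(=O)C(S(=O)c3ccccc3)=CO2)ccc1OCc1ccccc1 | intermediate
15 | (2S)-2-[4-(benzyloxy)-3-methoxyphenyl]-5,6,7-trimethoxy-4a-(phenylsulfinyl)-5-(trimethylsilyloxy)-4a,5,8,8a-tetrahydrochroman-4-one (sulfinyl cis to H-8a; isomers at C4a, C5, C8a and sulfur) | COc1cc([C@@H]2CC(=O)C3(S(=O)c4ccccc4)C(O2)CC(OC)=C(OC)C3(OC)O[Si](C)(C)C)ccc1OCc1ccccc1 | intermediate (not isolated)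
16 | (2S)-2-[4-(benzyloxy)-3-methoxyphenyl]-5,6,7-trimethoxy-5-(trimethylsilyloxy)-5,8-dihydrochroman-4-one (C5 epimers) | COc1cc([C@@H]2CC(=O)C3=C(O2)CC(OC)=C(OC)C3(OC)O[Si](C)(C)C)ccc1OCc1ccccc1 | intermediate (not isolated)
17 | (2S)-2-[4-(benzyloxy)-3-methoxyphenyl]-6,7-dimethoxy-5-(trimethylsilyloxy)chroman-4-one | COc1cc([C@@H]2CC(=O)c3c(O[Si](C)(C)C)c(OC)c(OC)cc3O2)ccc1OCc1ccccc1 | intermediate (not isolated)
18 | (2S)-2-[4-(benzyloxy)-3-methoxyphenyl]-5-hydroxy-6,7-dimethoxychroman-4-one | COc1cc([C@@H]2CC(=O)c3c(O)c(OC)c(OC)cc3O2)ccc1OCc1ccccc1 | intermediate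
19 | (2S)-2-[4-(benzyloxy)-3-methoxyphenyl]-5,6,7-trimethoxychroman-4-one | COc1cc([C@@H]2CC(=O)c3c(OC)c(OC)c(OC)cc3O2)ccc1OCc1ccccc1 | intermediate
20 | agecorynin E, (2S)-2-(4-hydroxy-3-methoxyphenyl)-5,6,7-trimethoxychroman-4-one | COc1cc([C@@H]2CC(=O)c3c(cc(OC)c(OC)c3OC)O2)ccc1O | target

**Step count**

Total: 9 steps. Longest linear sequence: 6 steps (steps 4, 5, 6, 7, 8, 9 from 8; the diene arm, steps 1, 2, 3, 7, 8, 9 from 1, is equally long).

**Steps most likely to fail**

Step 7 (proposed new method). Several processes could divert the step: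
- conjugate addition of the diene at C8a without closure of the second bond, followed by loss of sulfenic acid from the open-chain adduct;
- silyl transfer from the ketene acetal to the sulfinyl oxygen (Pummerer-type diversion);
- consumption of the diene by the benzenesulfenic acid released;
- a stepwise closure that places sulfinyl and H-8a trans, so that syn elimination cannot occur and opening of ring C at C8a–O1 takes over.

Fallback by known chemistry, setting out from 8 and returning at 19: Claisen-Schmidt condensation of 8 with commercial 2'-hydroxy-4',5',6'-trimethoxyacetophenone (CC(=O)c1c(O)cc(OC)c(OC)c1OC; KOH, EtOH, rt) should give (E)-3-[4-(benzyloxy)-3-methoxyphenyl]-1-(6-hydroxy-2,3,4-trimethoxyphenyl)prop-2-en-1-one F1. Intramolecular oxa-Michael cyclisation (NaOAc, EtOH, reflux) should give racemic 2-[4-(benzyloxy)-3-methoxyphenyl]-5,6,7-trimethoxychroman-4-one F2. Preparative chromatography on a cellulose tris(3,5-dimethylphenylcarbamate) phase would then deliver the (2S)-enantiomer 19, and the (2R)-enantiomer could be racemised with base through F1 and recycled. The route continues with step 9.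

Step 8. The hydrogen-bonded C5 hydroxyl may alkylate incompletely, and forcing the reaction may open ring C by E1cB elimination to the 2'-hydroxychalcone, which recloses with erosion of the C2 configuration. Fallback setting out from 18 and returning at 19: reduction of the ketone (NaBH4, THF/MeOH, 0 °C) should give (2S)-2-[4-(benzyloxy)-3-methoxyphenyl]-6,7-dimethoxychromane-4,5-diol F3 (mainly 2,4-cis), in which the phenol is no longer chelated and ring C cannot open. Methylation (K2CO3, MeI, acetone, rt) should give (2S)-2-[4-(benzyloxy)-3-methoxyphenyl]-5,6,7-trimethoxychroman-4-ol F4, and oxidation of the benzylic alcohol (MnO2, CH2Cl2, rt) returns 19.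

Step 5. The sulfenyl chloride may attack the electron-rich benzyloxy-methoxy arene in competition with C5, and the amine may open ring C by E1cB elimination with loss of configurational purity at C2. Fallback setting out from 11 and returning at 13: α-iodination (I2, pyridine, CH2Cl2, rt) should give (2S)-2-[4-(benzyloxy)-3-methoxyphenyl]-5-iodo-2,3-dihydro-4H-pyran-4-one F5, and C–S cross-coupling with thiophenol (Pd2(dba)3, Xantphos, iPr2NEt, dioxane, 80 °C) returns 13.

**Further compounds**

F1 | step 7 | (E)-3-[4-(benzyloxy)-3-methoxyphenyl]-1-(6-hydroxy-2,3,4-trimethoxyphenyl)prop-2-en-1-one | COc1cc(/C=C/C(=O)c2c(O)cc(OC)c(OC)c2OC)ccc1OCc1ccccc1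
F2 | step 7 | racemic 2-[4-(benzyloxy)-3-methoxyphenyl]-5,6,7-trimethoxychroman-4-one | COc1cc(C2CC(=O)c3c(OC)c(OC)c(OC)cc3O2)ccc1OCc1ccccc1
F3 | step 8 | (2S)-2-[4-(benzyloxy)-3-methoxyphenyl]-6,7-dimethoxychromane-4,5-diol (C4 epimers, mainly 2,4-cis) | COc1cc([C@@H]2CC(O)c3c(O)c(OC)c(OC)cc3O2)ccc1OCc1ccccc1
F4 | step 8 | (2S)-2-[4-(benzyloxy)-3-methoxyphenyl]-5,6,7-trimethoxychroman-4-ol (C4 epimers, mainly 2,4-cis) | COc1cc([C@@H]2CC(O)c3c(OC)c(OC)c(OC)cc3O2)ccc1OCc1ccccc1
F5 | step 5 | (2S)-2-[4-(benzyloxy)-3-methoxyphenyl]-5-iodo-2,3-dihydro-4H-pyran-4-one | COc1cc([C@@H]2CC(=O)C(I)=CO2)ccc1OCc1ccccc1
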